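Decide first what you will count: for the order in free catalyst, count the part of the catalyst charge that stray impurity has taken by the moment asked. Your one flask, larch, has been followed this far:

| flask | starting material | protic impurity | free catalyst | stray impurity | remark |
|---|---|---|---|---|---|
| larch | 0.11 M | 0.011 M | 55 µM | 34 µM | the very flask that is asked about, followed so far |
| flask | 0.11 M | 0.0110 M | 55 µM | 34 µM |  |

- larch (time / min: product / %, starting material / %): 0.250: 3.3, 95.6; 0.417: 3.0, 94.5; 0.667: 4.7, 91.9; 1.33: 8.5, 84.8; 2.00: 11.7, 80.2; 3.00: 16.4, 75.7

(standard deviation of a reading: 1 percentage point)

1. apparent order in free catalyst when 5.0 % of the starting material are converted (percent change of the rate of making product for one percent more free catalyst charged)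

- no earlier run changes the charge of free catalyst; that part of a forecast is a guess

My assumption is that stray impurity takes catalyst one for one. Then stray charge over catalyst charge, the poison share, is 61.8 %. If a part z of the charge has been taken and I hold that amount fixed while the charge is turned, working catalyst is the charge minus a fixed amount, so the order is one over (one minus z).

Turn the catalyst charge first. By hand, the order is 1 with nothing taken and 2.62 with the share fully taken. No earlier run changes this charge, so this step of my reckoning is a guess.

Turn the moment next. In larch, the 5.0 % mark falls between 0.250 min and 0.417 min, so look at how fast z grows. Product rate per starting material left, late window over first window, reads 80.3 %. This is a coarse reading, but it stays above the 38.2 % of the charge that a fully taken share leaves working. If I read that loss as z and scale it back in proportion to time, from 2.17 min to 0.309 min, my estimate of z is 0.0282, so my order is 1.03.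

Turn the protic impurity last. Its charge is 10.0 % of the starting material, and I take it to shift the moment without adding to the share.

The forecast is higher than mine, at 1.8, in its words “I expect something in between”.

    starting material + free catalyst → catalyst intermediate A (k = 80.0 /M/s)
    catalyst intermediate A ⇌ catalyst intermediate B (K = 2.60, k = 13.0 /s)
    catalyst intermediate B → free catalyst + product (k = 12.0 /s)
    starting material + protic impurity → quenched substrate (k = 0.130 /M/s)
    free catalyst + stray impurity → spent catalyst (k = 990 /M/s)

The flask gives 1.1. At the start of this flask, free catalyst entered catalyst intermediate A 260 times as fast as stray impurity turned it into spent catalyst. Held against the poison share, spent catalyst in this flask at 0.800 min is 34.1 % of the catalyst charge, which is 55.2 % of that share. After 80.0 min it stands at 61.8 %, against a share of 61.8 %.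

The data were generated by integration on assumed constants, noise included.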